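The 2-aryl-3-formylbenzofuran core is read as a rearranged chalcone: the formyl carbon, C3 and C2 form a three-carbon chain in which C3 carries the benzo ring through C3a (with the furan oxygen O1 on the adjacent C7a) and C2 carries the resorcinol ring. One oxidative 1,2-aryl shift with trivalent iodine moves the bromo-trioxygenated ring of a fully O-protected (E)-chalcone from the β- to the α-carbon, forging C3–C3a and leaving the old β-carbon as a dimethyl acetal, the masked CHO. The chalcone comes from aldol condensation of a benzyl/MOM-differentiated bromobenzaldehyde with 2,4-bis(benzyloxy)acetophenone; acid then closes the furan on the ketone, and the C5 side chain is attached last by Sonogashira coupling and hydrogenation.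

Key step: step 8

Remark: the target has no stereocentre. The 2-methoxy-2,3-dihydrobenzofuran of step 9 is carried on as a mixture of racemic diastereomers, since both centres vanish on aromatisation.

Step 1
Reactants: 1 5-methoxyresorcinol
Product: 2 1-methoxy-3,5-bis(methoxymethoxy)benzene
Conditions: NaH, MOMCl, DMF, 0 °C to rt
Reagents that add atoms: chloromethyl methyl ether (MOMCl), COCCl
Why: Double Williamson O-alkylation of the bis-phenoxide with the reactive α-chloro ether should cap both phenols as MOM acetals, which serve as the directing groups for the next metalation.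

Step 2
Reactants: 2 1-methoxy-3,5-bis(methoxymethoxy)benzene
Product: 4 4-methoxy-2,6-bis(methoxymethoxy)benzaldehyde, via aryllithium 3 (not isolated)
Conditions: n-BuLi, TMEDA, THF, 0 °C; DMF, 0 °C to rt; H2O
Reagents that add atoms: N,N-dimethylformamide (DMF), CN(C)C=O
Why: Directed ortho-metalation should occur at the carbon flanked by the two OMOM groups, where two chelating acetal oxygens cooperate, and formylation of aryllithium 3 with DMF then gives the symmetric aldehyde.

Step 3
Reactants: 4 4-methoxy-2,6-bis(methoxymethoxy)benzaldehyde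
Product: 5 2-hydroxy-4-methoxy-6-(methoxymethoxy)benzaldehyde
Conditions: 3 M aq. HCl, THF, rt, stopped at mono-cleavage
Reagents that add atoms: none
Why: Selective acetal hydrolysis is expected because the MOM group ortho to the formyl group is cleaved first and the hydrogen bond between the freed phenol and the carbonyl oxygen then slows loss of the second one.

Step 4
Reactants: 5 2-hydroxy-4-methoxy-6-(methoxymethoxy)benzaldehyde
Product: 6 3-bromo-2-hydroxy-4-methoxy-6-(methoxymethoxy)benzaldehyde
Conditions: NBS (1.0 equiv), i-Pr2NH (cat.), CH2Cl2, 0 °C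
Reagents that add atoms: N-bromosuccinimide (NBS), O=C1CCC(=O)N1Br
Why: Amine-mediated electrophilic aromatic bromination delivers bromine ortho to the free phenol, at the carbon between OH and OMe, which is also less crowded than the carbon between OMe and OMOM, and the acid-free medium spares the MOM acetal.

Step 5
Reactants: 6 3-bromo-2-hydroxy-4-methoxy-6-(methoxymethoxy)benzaldehyde
Product: 7 2-(benzyloxy)-3-bromo-4-methoxy-6-(methoxymethoxy)benzaldehyde
Conditions: BnBr, K2CO3, DMF, 60 °C
Reagents that add atoms: benzyl bromide, BrCc1ccccc1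
Why: Williamson etherification of the acidic chelated phenoxide puts an acid-stable benzyl group on the oxygen next to bromine, while the oxygen destined for the furan keeps the acid-labile MOM group.

Step 6
Reactants: 8 2,4-dihydroxyacetophenone
Product: 9 2,4-bis(benzyloxy)acetophenone
Conditions: BnBr (2.4 equiv), K2CO3, DMF, 80 °C
Reagents that add atoms: benzyl bromide, BrCc1ccccc1
Why: Double Williamson etherification in hot DMF also alkylates the hydrogen-bonded ortho phenol, so that no oxygen of this ring can later attack the rearranged chain or be oxidised.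

Step 7
Reactants: 7 2-(benzyloxy)-3-bromo-4-methoxy-6-(methoxymethoxy)benzaldehyde; 9 2,4-bis(benzyloxy)acetophenone
Product: 11 (E)-3-[2-(benzyloxy)-3-bromo-4-methoxy-6-(methoxymethoxy)phenyl]-1-[2,4-bis(benzyloxy)phenyl]prop-2-en-1-one, via aldol adduct 10 (not isolated)
Conditions: KOH, EtOH/THF, rt to 40 °C
Reagents that add atoms: none
Why: In this Claisen–Schmidt condensation the acetophenone enolate adds to the non-enolisable aldehyde and E1cB loss of water from aldol adduct 10 gives the conjugated enone as its more stable E isomer, the ethers and the aryl bromide being inert to hydroxide.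

Step 8
Reactants: 11 (E)-3-[2-(benzyloxy)-3-bromo-4-methoxy-6-(methoxymethoxy)phenyl]-1-[2,4-bis(benzyloxy)phenyl]prop-2-en-1-one
Product: 13 2-[2-(benzyloxy)-3-bromo-4-methoxy-6-(methoxymethoxy)phenyl]-1-[2,4-bis(benzyloxy)phenyl]-3,3-dimethoxypropan-1-one, via iodane adduct 12 (not isolated)
Conditions: PhI(OH)OTs (1.2 equiv), HC(OMe)3/MeOH/CH2Cl2, rt
Reagents that add atoms: methanol, CO
Why: The trivalent-iodine electrophile (PhI(OMe)OTs formed in methanol) adds to the enone C=C while methanol attacks the benzylic β-carbon, giving the α-iodanyl β-methoxy ketone 12; iodobenzene then leaves with participation of the β-aryl ring, which bridges as a phenonium ion and ends on the α-carbon, and the β-methoxy oxocarbenium ion left behind is trapped by methanol as the dimethyl acetal. This is the known oxidative 1,2-aryl migration of chalcones to 1,2-diaryl-3,3-dimethoxypropan-1-ones, the isoflavone-type rearrangement run with Tl(NO3)3 or hypervalent iodine. No ring is closed here: the step only makes the C–C bond that becomes C3–C3a, and the furan is closed in steps 9 and 10. The single new stereocentre, the α-carbon, forms racemic under no control and is erased when the furan aromatises. The step needs exclusive migration of the bromo-trioxygenated ring and attack of the oxidant on the enone only; the first is secured by the two ortho and one para oxygen donors that stabilise the phenonium ion, the second by the capping of every phenol and by conjugation of both rings to the carbonyl. Trimethyl orthoformate consumes the water released, so that the MOM ether and the new acetal should survive the TsOH formed.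

Step 9
Reactants: 13 2-[2-(benzyloxy)-3-bromo-4-methoxy-6-(methoxymethoxy)phenyl]-1-[2,4-bis(benzyloxy)phenyl]-3,3-dimethoxypropan-1-one
Product: 15 [4-(benzyloxy)-5-bromo-2,6-dimethoxy-2,3-dihydrobenzofuran-3-yl][2,4-bis(benzyloxy)phenyl]methanone, via free phenol acetal 14 (not isolated)
Conditions: p-TsOH·H2O (0.2 equiv), MeOH/THF, 40 °C
Reagents that add atoms: none
Why: Acid-catalysed acetal exchange: methanolysis of the MOM ether frees the one phenol, which displaces a methoxy group of the neighbouring dimethyl acetal through its oxocarbenium ion (5-exo closure) to give the cyclic mixed acetal, while methanol traps the methoxymethyl cation and the benzyl ethers stay intact.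

Step 10
Reactants: 15 [4-(benzyloxy)-5-bromo-2,6-dimethoxy-2,3-dihydrobenzofuran-3-yl][2,4-bis(benzyloxy)phenyl]methanone
Product: 17 2-[2,4-bis(benzyloxy)phenyl]-4-(benzyloxy)-5-bromo-6-methoxybenzofuran-3-carbaldehyde, via ring-opened enol ether 16 (not isolated)
Conditions: p-TsOH·H2O (2 equiv), (CF3)2CHOH, rt
Reagents that add atoms: water, O
Why: In this known acid-mediated cyclodehydration of 3-acyl-2-alkoxy-2,3-dihydrobenzofurans to 3-formylbenzofurans, the sulfonic acid in the ionising, weakly nucleophilic fluoro alcohol reopens the cyclic acetal to enol ether 16, the phenol adds to the protonated aryl ketone (5-exo-trig), and loss of water with aromatisation followed by hydrolysis of the methoxymethylene oxocarbenium ion by the hydrate water gives the aldehyde.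

Step 11
Reactants: 17 2-[2,4-bis(benzyloxy)phenyl]-4-(benzyloxy)-5-bromo-6-methoxybenzofuran-3-carbaldehyde; 18 2-methylbut-3-yn-2-ol
Product: 19 2-[2,4-bis(benzyloxy)phenyl]-4-(benzyloxy)-5-(3-hydroxy-3-methylbut-1-yn-1-yl)-6-methoxybenzofuran-3-carbaldehyde
Conditions: PdCl2(MeCN)2 (5 mol %), 2-dicyclohexylphosphino-2',4',6'-triisopropylbiphenyl (XPhos, 15 mol %), Cs2CO3, MeCN, 80 °C
Reagents that add atoms: none
Why: In this copper-free Sonogashira coupling the bulky electron-rich biaryl phosphine should give a monoligated zerovalent palladium species that inserts into the electron-rich C–Br bond flanked by two alkoxy groups, and the acetylide formed with carbonate couples without copper-induced alkyne dimerisation, the aldehyde and benzyl ethers being inert.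

Step 12
Reactants: 19 2-[2,4-bis(benzyloxy)phenyl]-4-(benzyloxy)-5-(3-hydroxy-3-methylbut-1-yn-1-yl)-6-methoxybenzofuran-3-carbaldehyde
Product: 20 ebenfuran V
Conditions: H2 (1 atm), 10% Pd/C, EtOAc, rt
Reagents that add atoms: none
Why: Heterogeneous hydrogenation and hydrogenolysis over palladium saturate the alkyne and cleave the three benzyl ethers to toluene, whereas the formyl group (a vinylogous ester of the furan oxygen, hydrogen-bonded to the new C4 phenol) and the tertiary alcohol should survive in neutral ethyl acetate.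

Compound list
1 | 5-methoxyresorcinol (5-methoxybenzene-1,3-diol) | COc1cc(O)cc(O)c1 | starting material
2 | 1-methoxy-3,5-bis(methoxymethoxy)benzene | COCOc1cc(OC)cc(OCOC)c1 | intermediate
3 | [4-methoxy-2,6-bis(methoxymethoxy)phenyl]lithium | [Li]c1c(OCOC)cc(OC)cc1OCOC | intermediate
4 | 4-methoxy-2,6-bis(methoxymethoxy)benzaldehyde | COCOc1cc(OC)cc(OCOC)c1C=O | intermediate
5 | 2-hydroxy-4-methoxy-6-(methoxymethoxy)benzaldehyde | COCOc1cc(OC)cc(O)c1C=O | intermediate
6 | 3-bromo-2-hydroxy-4-methoxy-6-(methoxymethoxy)benzaldehyde | O=Cc1c(O)c(Br)c(OC)cc1OCOC | intermediate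
7 | 2-(benzyloxy)-3-bromo-4-methoxy-6-(methoxymethoxy)benzaldehyde | O=Cc1c(OCc2ccccc2)c(Br)c(OC)cc1OCOC | intermediate
8 | 2,4-dihydroxyacetophenone | CC(=O)c1ccc(O)cc1O | starting material
9 | 2,4-bis(benzyloxy)acetophenone | CC(=O)c1ccc(OCc2ccccc2)cc1OCc1ccccc1 | intermediate
10 | racemic 3-[2-(benzyloxy)-3-bromo-4-methoxy-6-(methoxymethoxy)phenyl]-1-[2,4-bis(benzyloxy)phenyl]-3-hydroxypropan-1-one (aldol adduct) | O=C(CC(O)c1c(OCc2ccccc2)c(Br)c(OC)cc1OCOC)c1ccc(OCc2ccccc2)cc1OCc1ccccc1 | intermediate
11 | (E)-3-[2-(benzyloxy)-3-bromo-4-methoxy-6-(methoxymethoxy)phenyl]-1-[2,4-bis(benzyloxy)phenyl]prop-2-en-1-one | O=C(/C=C/c1c(OCc2ccccc2)c(Br)c(OC)cc1OCOC)c1ccc(OCc2ccccc2)cc1OCc1ccccc1 | intermediate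
12 | 3-[2-(benzyloxy)-3-bromo-4-methoxy-6-(methoxymethoxy)phenyl]-1-[2,4-bis(benzyloxy)phenyl]-3-methoxy-2-[phenyl(tosyloxy)iodanyl]propan-1-one (racemic, relative configuration not defined) | COC(c1c(OCc2ccccc2)c(Br)c(OC)cc1OCOC)C(C(=O)c1ccc(OCc2ccccc2)cc1OCc1ccccc1)I(OS(=O)(=O)c1ccc(C)cc1)c1ccccc1 | intermediate
13 | racemic 2-[2-(benzyloxy)-3-bromo-4-methoxy-6-(methoxymethoxy)phenyl]-1-[2,4-bis(benzyloxy)phenyl]-3,3-dimethoxypropan-1-one | COC(OC)C(c1c(OCc2ccccc2)c(Br)c(OC)cc1OCOC)C(=O)c1ccc(OCc2ccccc2)cc1OCc1ccccc1 | intermediate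
14 | racemic 2-[2-(benzyloxy)-3-bromo-6-hydroxy-4-methoxyphenyl]-1-[2,4-bis(benzyloxy)phenyl]-3,3-dimethoxypropan-1-one | COC(OC)C(c1c(OCc2ccccc2)c(Br)c(OC)cc1O)C(=O)c1ccc(OCc2ccccc2)cc1OCc1ccccc1 | intermediate
15 | [4-(benzyloxy)-5-bromo-2,6-dimethoxy-2,3-dihydrobenzofuran-3-yl][2,4-bis(benzyloxy)phenyl]methanone (racemic, mixture of C2/C3 diastereomers, trans expected to prevail) | COC1Oc2cc(OC)c(Br)c(OCc3ccccc3)c2C1C(=O)c1ccc(OCc2ccccc2)cc1OCc1ccccc1 | intermediate
16 | 2-[2-(benzyloxy)-3-bromo-6-hydroxy-4-methoxyphenyl]-1-[2,4-bis(benzyloxy)phenyl]-3-methoxyprop-2-en-1-one (double-bond geometry not defined) | COC=C(c1c(OCc2ccccc2)c(Br)c(OC)cc1O)C(=O)c1ccc(OCc2ccccc2)cc1OCc1ccccc1 | intermediate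
17 | 2-[2,4-bis(benzyloxy)phenyl]-4-(benzyloxy)-5-bromo-6-methoxybenzofuran-3-carbaldehyde | COc1cc2oc(-c3ccc(OCc4ccccc4)cc3OCc3ccccc3)c(C=O)c2c(OCc2ccccc2)c1Br | intermediate
18 | 2-methylbut-3-yn-2-ol | CC(C)(O)C#C | starting material
19 | 2-[2,4-bis(benzyloxy)phenyl]-4-(benzyloxy)-5-(3-hydroxy-3-methylbut-1-yn-1-yl)-6-methoxybenzofuran-3-carbaldehyde | COc1cc2oc(-c3ccc(OCc4ccccc4)cc3OCc3ccccc3)c(C=O)c2c(OCc2ccccc2)c1C#CC(C)(C)O | intermediate
20 | ebenfuran V, 2-(2,4-dihydroxyphenyl)-4-hydroxy-5-(3-hydroxy-3-methylbutyl)-6-methoxybenzofuran-3-carbaldehyde (achiral) | COc1cc2oc(-c3ccc(O)cc3O)c(C=O)c2c(O)c1CCC(C)(C)O | target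

Total step count: 12. Longest linear sequence: 11 steps (steps 1 to 5 and 7 to 12, from 5-methoxyresorcinol); step 6 is a one-step side branch.

Steps most likely to fail

Step 10. Aromatisation may run in the wrong sense: the cyclic acetal can lose methanol across C2–C3 faster than it reopens, which leads to a 3-aroylbenzofuran, and the strong acid in the ionising solvent may begin to strip benzyl groups. In the fallback the formyl group is not taken from the rearranged carbon but introduced by electrophilic substitution after an unambiguous furan closure. It sets out from 13. Aqueous HCl in THF should hydrolyse the MOM ether and the dimethyl acetal to the lactol [4-(benzyloxy)-5-bromo-2-hydroxy-6-methoxy-2,3-dihydrobenzofuran-3-yl][2,4-bis(benzyloxy)phenyl]methanone F1. Aqueous NaOH in ethanol then removes the formyl carbon from the open β-keto aldehyde form by retro-Claisen cleavage, giving the deoxybenzoin 2-[2-(benzyloxy)-3-bromo-6-hydroxy-4-methoxyphenyl]-1-[2,4-bis(benzyloxy)phenyl]ethan-1-one F2, in which the ketone is the only electrophile left for the phenol. p-TsOH in toluene at reflux cyclodehydrates it to 2-[2,4-bis(benzyloxy)phenyl]-4-(benzyloxy)-5-bromo-6-methoxybenzofuran F3. Vilsmeier–Haack formylation (POCl3, DMF, then aqueous NaOAc) at C3, the enol-ether carbon of the 2-arylbenzofuran, should then give 17, where the fallback comes back to the route; C7 is the site that could compete.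

Step 8. The oxidant may attack the electron-rich arene C–H between OMe and OMOM instead of the hindered enone, or the TsOH released may remove the MOM group early so that phenol oxidation competes with the aryl shift. The fallback avoids the iodine oxidant and reaches the same 1,2-diaryl three-carbon skeleton through an epoxide. It sets out from 11. Weitz–Scheffer epoxidation (H2O2, NaOH, MeOH/THF, 0 °C to rt) should give the racemic trans-epoxide {3-[2-(benzyloxy)-3-bromo-4-methoxy-6-(methoxymethoxy)phenyl]oxiran-2-yl}[2,4-bis(benzyloxy)phenyl]methanone F4. BF3·OEt2 in CH2Cl2 at −20 °C opens it at the benzylic carbon, and a 1,2-shift of the aroyl group (Meinwald-type rearrangement of a chalcone epoxide) gives the keto aldehyde 2-[2-(benzyloxy)-3-bromo-4-methoxy-6-(methoxymethoxy)phenyl]-3-[2,4-bis(benzyloxy)phenyl]-3-oxopropanal F5. p-TsOH·H2O in methanol at 40 °C then removes the MOM group and closes the cyclic methyl acetal, so that the fallback comes back to the route at 15.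

Step 12. The formyl group may be over-reduced during the long exposure that the crowded C4 benzyl ether and the hindered alkyne require. In the fallback the aldehyde is masked through the reduction. It sets out from 19. HC(OMe)3 and MeOH with catalytic PPTS at rt should give the dimethyl acetal 4-[4-(benzyloxy)-2-[2,4-bis(benzyloxy)phenyl]-3-(dimethoxymethyl)-6-methoxybenzofuran-5-yl]-2-methylbut-3-yn-2-ol F6. Hydrogenation over 10% Pd/C in EtOAc with a trace of Et3N then saturates the alkyne and cleaves the benzyl ethers to give 4-[2-(2,4-dihydroxyphenyl)-3-(dimethoxymethyl)-4-hydroxy-6-methoxybenzofuran-5-yl]-2-methylbutan-2-ol F7. Aqueous acetic acid in THF at rt, too weak to ionise the tertiary alcohol, hydrolyses the acetal, and the fallback comes back to the route at 20.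

Further compounds
F1 | step 10 | [4-(benzyloxy)-5-bromo-2-hydroxy-6-methoxy-2,3-dihydrobenzofuran-3-yl][2,4-bis(benzyloxy)phenyl]methanone (racemic lactol, mixture of diastereomers) | OC1Oc2cc(OC)c(Br)c(OCc3ccccc3)c2C1C(=O)c1ccc(OCc2ccccc2)cc1OCc1ccccc1
F2 | step 10 | 2-[2-(benzyloxy)-3-bromo-6-hydroxy-4-methoxyphenyl]-1-[2,4-bis(benzyloxy)phenyl]ethan-1-one | O=C(Cc1c(OCc2ccccc2)c(Br)c(OC)cc1O)c1ccc(OCc2ccccc2)cc1OCc1ccccc1
F3 | step 10 | 2-[2,4-bis(benzyloxy)phenyl]-4-(benzyloxy)-5-bromo-6-methoxybenzofuran | COc1cc2oc(-c3ccc(OCc4ccccc4)cc3OCc3ccccc3)cc2c(OCc2ccccc2)c1Br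
F4 | step 8 | {3-[2-(benzyloxy)-3-bromo-4-methoxy-6-(methoxymethoxy)phenyl]oxiran-2-yl}[2,4-bis(benzyloxy)phenyl]methanone (racemic trans-epoxide, one enantiomer drawn) | O=C([C@@H]1O[C@H]1c1c(OCc2ccccc2)c(Br)c(OC)cc1OCOC)c1ccc(OCc2ccccc2)cc1OCc1ccccc1
F5 | step 8 | racemic 2-[2-(benzyloxy)-3-bromo-4-methoxy-6-(methoxymethoxy)phenyl]-3-[2,4-bis(benzyloxy)phenyl]-3-oxopropanal | O=CC(c1c(OCc2ccccc2)c(Br)c(OC)cc1OCOC)C(=O)c1ccc(OCc2ccccc2)cc1OCc1ccccc1
F6 | step 12 | 4-[4-(benzyloxy)-2-[2,4-bis(benzyloxy)phenyl]-3-(dimethoxymethyl)-6-methoxybenzofuran-5-yl]-2-methylbut-3-yn-2-ol | COc1cc2oc(-c3ccc(OCc4ccccc4)cc3OCc3ccccc3)c(C(OC)OC)c2c(OCc2ccccc2)c1C#CC(C)(C)O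
F7 | step 12 | 4-[2-(2,4-dihydroxyphenyl)-3-(dimethoxymethyl)-4-hydroxy-6-methoxybenzofuran-5-yl]-2-methylbutan-2-ol | COc1cc2oc(-c3ccc(O)cc3O)c(C(OC)OC)c2c(O)c1CCC(C)(C)O
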